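**Retrosynthetic overview**
- Last bonds broken: the two O–Si bonds (global desilylation), then the exocyclic N–C(amidine) bond, which is made by condensing a 2-aminoimidazole with 1-methylparabanic acid.
- The C2–NH2 group of the imidazole comes from C2–H by lithiation, azide transfer and reduction.
- Key disconnection: the C4–CH(OH)Ar bond and the only stereocentre come from a 4-iodoimidazole and 4-methoxybenzaldehyde by a new catalytic enantioselective imidazol-4-yl transfer (Mg to Ti, H8-BINOL/Ti(OiPr)4).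
- The C5–CH2Ar bond comes from regioselective iodine–magnesium exchange of 4,5-diiodo-1-methylimidazole, aldehyde addition and ionic deoxygenation.
- Ring order: no ring is built. The imidazole core is bought and substituted C5, then C4, then C2; the imidazoledione ring is brought in intact and attached in the penultimate step.

Assumption: the descriptor in the given SMILES corresponds to the (R)-carbinol (CIP order OH > imidazol-4-yl > 4-methoxyphenyl > H). TBS = tert-butyldimethylsilyl, TBSO = TBS ether oxygen; compounds 1, 2, 6 and 14 are catalogue chemicals.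

**Route**

Step 1
Reactants: 1 4,5-diiodo-1-methyl-1H-imidazole; 2 4-(TBSO)benzaldehyde
Product: 4 racemic [4-(TBSO)phenyl](4-iodo-1-methyl-1H-imidazol-5-yl)methanol, via 5-imidazolylmagnesium bromide 3 (not isolated)
Conditions: EtMgBr (1.05 equiv), THF/CH2Cl2, 0 °C to rt, 30 min; then 2, 0 °C to rt; H2O quench
Reagents that add atoms: none
Why: Iodine–magnesium exchange is selective for the C5 iodide next to N-methyl, and the resulting Grignard reagent adds to the aldehyde (Grignard addition); the new carbinol centre is racemic and is removed in step 2.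

Step 2
Reactants: 4 racemic [4-(TBSO)phenyl](4-iodo-1-methyl-1H-imidazol-5-yl)methanol
Product: 5 5-[4-(TBSO)benzyl]-4-iodo-1-methyl-1H-imidazole
Conditions: Et3SiH (3 equiv), TFA/CH2Cl2 (1:3), 0 °C to 40 °C
Reagents that add atoms: none
Why: Ionic hydrogenation (silane/acid deoxygenation) proceeds through the 4-siloxybenzyl cation, while the aryl silyl ether and the C4 iodide tolerate TFA.

Step 3
Reactants: 5 5-[4-(TBSO)benzyl]-4-iodo-1-methyl-1H-imidazole; 6 4-methoxybenzaldehyde
Product: 9 (R)-{5-[4-(TBSO)benzyl]-1-methyl-1H-imidazol-4-yl}(4-methoxyphenyl)methanol, via imidazol-4-ylmagnesium chloride 7 (not isolated), via imidazol-4-yltitanium triisopropoxide 8 (not isolated)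
Conditions: iPrMgCl·LiCl (1.1 equiv), THF, 0 °C to rt, 1 h; ClTi(OiPr)3 (1.15 equiv), −40 to 0 °C; this solution added over 3 h to 6 (1.5 equiv), (S)-H8-BINOL (10 mol%), Ti(OiPr)4 (1.5 equiv), CH2Cl2, 0 °C; H2O quench
Reagents that add atoms: none
Why: Proposed new method: the first catalytic enantioselective transfer of an imidazol-4-yl group (free C2–H, basic N3 beside the C–metal bond) to an aldehyde, in which iodine–magnesium exchange and Mg-to-Ti transmetalation give the non-basic, weakly nucleophilic heteroaryl–Ti(OiPr)3 8 that adds to 6 only inside the alkoxide-bridged dititanium complex formed with [(S)-H8-BINOLate]Ti(OiPr)2, where the aldehyde sits on the chiral tetravalent titanium centre with its Re face shielded by the ligand so that the imidazolyl group is delivered from the second titanium to the Si face to give the (R)-carbinol, while excess Ti(OiPr)4 ties up N3 and strips the N,O-chelating product alkoxide from the catalyst; the closest known reaction type is the titanium/BINOL-type-catalysed enantioselective addition of Grignard-derived aryl-, thienyl- and 3-pyridyltitanium reagents to aromatic aldehydes.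

Step 4
Reactants: 9 (R)-{5-[4-(TBSO)benzyl]-1-methyl-1H-imidazol-4-yl}(4-methoxyphenyl)methanol
Product: 10 4-[(R)-(TBSO)(4-methoxyphenyl)methyl]-5-[4-(TBSO)benzyl]-1-methyl-1H-imidazole
Conditions: TBSCl (2 equiv), imidazole (4 equiv), DMAP (0.1 equiv), DMF, rt to 35 °C
Reagents that add atoms: tert-butyldimethylsilyl chloride, CC(C)(C)[Si](C)(C)Cl
Why: Standard O-silylation (Corey protocol) under basic, Lewis-acid-free conditions does not break the ionisable doubly benzylic C–O bond, so the configuration is retained.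

Step 5
Reactants: 10 4-[(R)-(TBSO)(4-methoxyphenyl)methyl]-5-[4-(TBSO)benzyl]-1-methyl-1H-imidazole
Product: 12 2-azido-4-[(R)-(TBSO)(4-methoxyphenyl)methyl]-5-[4-(TBSO)benzyl]-1-methyl-1H-imidazole, via 2-lithioimidazole 11 (not isolated)
Conditions: n-BuLi (1.05 equiv), THF, −78 °C, 20 min; TsN3 (1.2 equiv), −78 °C to rt
Reagents that add atoms: 4-methylbenzenesulfonyl azide (tosyl azide), Cc1ccc(cc1)S(=O)(=O)N=[N+]=[N-]
Why: C2 of a 1-methylimidazole is the kinetically most acidic C–H, and the 2-lithio species undergoes electrophilic azide transfer from tosyl azide (the triazenyl anion fragments to azide and sulfinate), leaving the carbinol centre untouched.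

Step 6
Reactants: 12 2-azido-4-[(R)-(TBSO)(4-methoxyphenyl)methyl]-5-[4-(TBSO)benzyl]-1-methyl-1H-imidazole
Product: 13 4-[(R)-(TBSO)(4-methoxyphenyl)methyl]-5-[4-(TBSO)benzyl]-1-methyl-1H-imidazol-2-amine
Conditions: H2 (1 atm), 5% Pd/CaCO3 poisoned with Pb(OAc)2, EtOAc, rt; used crude in step 7
Reagents that add atoms: none
Why: Catalytic hydrogenation of the azide over poisoned palladium is chemoselective and does not hydrogenolyse the benzylic C–O bond.

Step 7
Reactants: 13 4-[(R)-(TBSO)(4-methoxyphenyl)methyl]-5-[4-(TBSO)benzyl]-1-methyl-1H-imidazol-2-amine; 14 1-methylimidazolidine-2,4,5-trione (1-methylparabanic acid)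
Product: 16 4-({4-[(R)-(TBSO)(4-methoxyphenyl)methyl]-5-[4-(TBSO)benzyl]-1-methyl-1H-imidazol-2-yl}amino)-1-methyl-1H-imidazole-2,5-dione, via O-silylated parabanic acid 15 (not isolated)
Conditions: 14, BSA (3 equiv), MeCN, rt, 1 h; then 13, toluene, 110 °C, 12 h; aqueous work-up
Reagents that add atoms: none
Why: Addition–elimination of the exocyclic primary amine at the C4 silyl imidate carbon of 15 gives the cyclic acylamidine (the condensation used for this alkaloid family) under neutral conditions that leave the silyl ethers and the stereocentre intact.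

Step 8
Reactants: 16 4-({4-[(R)-(TBSO)(4-methoxyphenyl)methyl]-5-[4-(TBSO)benzyl]-1-methyl-1H-imidazol-2-yl}amino)-1-methyl-1H-imidazole-2,5-dione
Product: 17 4-({4-[(R)-hydroxy(4-methoxyphenyl)methyl]-5-(4-hydroxybenzyl)-1-methyl-1H-imidazol-2-yl}amino)-1-methyl-1H-imidazole-2,5-dione
Conditions: TBAF (3 equiv), AcOH (3 equiv), THF, 0 °C to rt
Reagents that add atoms: none
Why: Fluoride-mediated desilylation cleaves both the aryl and the benzhydryl-type silyl ether, and the AcOH buffer avoids both carbocation formation at the carbinol (no racemisation) and base attack on the imidazoledione ring.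

**Compound list**

1 | 4,5-diiodo-1-methyl-1H-imidazole | Cn1cnc(I)c1I | starting material
2 | 4-[(tert-butyldimethylsilyl)oxy]benzaldehyde | O=Cc1ccc(O[Si](C)(C)C(C)(C)C)cc1 | starting material
3 | (4-iodo-1-methyl-1H-imidazol-5-yl)magnesium bromide | Cn1cnc(I)c1[Mg]Br | intermediate
4 | racemic [4-(TBSO)phenyl](4-iodo-1-methyl-1H-imidazol-5-yl)methanol | Cn1cnc(I)c1C(O)c1ccc(O[Si](C)(C)C(C)(C)C)cc1 | intermediate
5 | 5-[4-(TBSO)benzyl]-4-iodo-1-methyl-1H-imidazole | Cn1cnc(I)c1Cc1ccc(O[Si](C)(C)C(C)(C)C)cc1 | intermediate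
6 | 4-methoxybenzaldehyde | COc1ccc(C=O)cc1 | starting material
7 | {5-[4-(TBSO)benzyl]-1-methyl-1H-imidazol-4-yl}magnesium chloride | Cn1cnc([Mg]Cl)c1Cc1ccc(O[Si](C)(C)C(C)(C)C)cc1 | intermediate
8 | {5-[4-(TBSO)benzyl]-1-methyl-1H-imidazol-4-yl}titanium triisopropoxide | Cn1cnc([Ti](OC(C)C)(OC(C)C)OC(C)C)c1Cc1ccc(O[Si](C)(C)C(C)(C)C)cc1 | intermediate
9 | (R)-{5-[4-(TBSO)benzyl]-1-methyl-1H-imidazol-4-yl}(4-methoxyphenyl)methanol | COc1ccc([C@@H](O)c2ncn(C)c2Cc2ccc(O[Si](C)(C)C(C)(C)C)cc2)cc1 | intermediate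
10 | 4-[(R)-(TBSO)(4-methoxyphenyl)methyl]-5-[4-(TBSO)benzyl]-1-methyl-1H-imidazole | COc1ccc([C@@H](O[Si](C)(C)C(C)(C)C)c2ncn(C)c2Cc2ccc(O[Si](C)(C)C(C)(C)C)cc2)cc1 | intermediate
11 | {4-[(R)-(TBSO)(4-methoxyphenyl)methyl]-5-[4-(TBSO)benzyl]-1-methyl-1H-imidazol-2-yl}lithium | COc1ccc([C@@H](O[Si](C)(C)C(C)(C)C)c2nc([Li])n(C)c2Cc2ccc(O[Si](C)(C)C(C)(C)C)cc2)cc1 | intermediate
12 | 2-azido-4-[(R)-(TBSO)(4-methoxyphenyl)methyl]-5-[4-(TBSO)benzyl]-1-methyl-1H-imidazole | COc1ccc([C@@H](O[Si](C)(C)C(C)(C)C)c2nc(N=[N+]=[N-])n(C)c2Cc2ccc(O[Si](C)(C)C(C)(C)C)cc2)cc1 | intermediate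
13 | 4-[(R)-(TBSO)(4-methoxyphenyl)methyl]-5-[4-(TBSO)benzyl]-1-methyl-1H-imidazol-2-amine | COc1ccc([C@@H](O[Si](C)(C)C(C)(C)C)c2nc(N)n(C)c2Cc2ccc(O[Si](C)(C)C(C)(C)C)cc2)cc1 | intermediate
14 | 1-methylimidazolidine-2,4,5-trione (1-methylparabanic acid) | CN1C(=O)NC(=O)C1=O | starting material
15 | 1-methyl-4-[(trimethylsilyl)oxy]-1H-imidazole-2,5-dione | CN1C(=O)N=C(O[Si](C)(C)C)C1=O | intermediate
16 | 4-({4-[(R)-(TBSO)(4-methoxyphenyl)methyl]-5-[4-(TBSO)benzyl]-1-methyl-1H-imidazol-2-yl}amino)-1-methyl-1H-imidazole-2,5-dione | COc1ccc([C@@H](O[Si](C)(C)C(C)(C)C)c2nc(NC3=NC(=O)N(C)C3=O)n(C)c2Cc2ccc(O[Si](C)(C)C(C)(C)C)cc2)cc1 | intermediate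
17 | 4-({4-[(R)-hydroxy(4-methoxyphenyl)methyl]-5-(4-hydroxybenzyl)-1-methyl-1H-imidazol-2-yl}amino)-1-methyl-1H-imidazole-2,5-dione | COc1ccc([C@@H](O)c2nc(NC3=NC(=O)N(C)C3=O)n(C)c2Cc2ccc(O)cc2)cc1 | target

**Totals**
Total step count: 8. Longest linear sequence: 8 steps (1 to 17); the other inputs (2, 6, 14) are bought.

**Three steps most likely to fail**

Step 3 (the proposed new reaction). The risks are N3-bridged aggregation of 8, a racemic background addition promoted by magnesium and lithium salts, and a low or reversed sense of induction. The Si-face sense for the (S)-ligand is assigned by analogy and must be checked by chiral HPLC and Mosher ester analysis of 9; if it is reversed, (R)-H8-BINOL is used. The fallback uses known chemistry, sets out from 5 and comes back at 9. Grignard reagent 7 is prepared as in step 3 and added directly to 6 in THF at 0 °C without titanium or ligand, a plain Grignard addition that gives the racemic carbinol F1. Preparative chiral supercritical-fluid chromatography of F1 (amylose tris(3,5-dimethylphenylcarbamate) phase, CO2/MeOH with 0.1% Et2NH) gives 9. The unwanted (S)-carbinol F2 is recycled by MnO2 oxidation in CH2Cl2 to the ketone F3 and NaBH4 reduction in MeOH back to F1.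

Step 5. The risks are competing deprotonation of the doubly benzylic C–H (loss of ee or a retro-Brook silyl shift) and incomplete fragmentation of the triazenyl salt. The fallback avoids strong base, sets out from 10 and comes back at 12. Electrophilic bromination with NBS (THF, 0 °C, dark) at the only free ring position gives the 2-bromoimidazole F4. Ullmann-type azidation (NaN3, CuI 10 mol%, N,N'-dimethylethylenediamine, sodium ascorbate, EtOH/H2O, 80 °C) then replaces bromide by azide to give 12.

Step 8. The risks are fluoride or phenoxide attack on the imidazoledione ring and slow cleavage of the hindered benzhydryl silyl ether. The fallback changes the order of the endgame, sets out from 13 and comes back at 17. TBAF/AcOH in THF desilylates 13 to the aminodiol F5. BSA (5 equiv, MeCN, rt) silylates both hydroxyl groups in the flask to give the bis(trimethylsilyl) ether F6. F6 condenses with 15 in toluene at 110 °C, as in step 7, to give the bis(trimethylsilyl) ether F7 of the target. Stirring in MeOH at rt removes the trimethylsilyl groups and gives 17.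

**Further compounds**

F1 | step 3 | racemic {5-[4-(TBSO)benzyl]-1-methyl-1H-imidazol-4-yl}(4-methoxyphenyl)methanol | COc1ccc(C(O)c2ncn(C)c2Cc2ccc(O[Si](C)(C)C(C)(C)C)cc2)cc1
F2 | step 3 | (S)-{5-[4-(TBSO)benzyl]-1-methyl-1H-imidazol-4-yl}(4-methoxyphenyl)methanol | COc1ccc([C@H](O)c2ncn(C)c2Cc2ccc(O[Si](C)(C)C(C)(C)C)cc2)cc1
F3 | step 3 | {5-[4-(TBSO)benzyl]-1-methyl-1H-imidazol-4-yl}(4-methoxyphenyl)methanone | COc1ccc(C(=O)c2ncn(C)c2Cc2ccc(O[Si](C)(C)C(C)(C)C)cc2)cc1
F4 | step 5 | 2-bromo-4-[(R)-(TBSO)(4-methoxyphenyl)methyl]-5-[4-(TBSO)benzyl]-1-methyl-1H-imidazole | COc1ccc([C@@H](O[Si](C)(C)C(C)(C)C)c2nc(Br)n(C)c2Cc2ccc(O[Si](C)(C)C(C)(C)C)cc2)cc1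
F5 | step 8 | 4-({2-amino-4-[(R)-hydroxy(4-methoxyphenyl)methyl]-1-methyl-1H-imidazol-5-yl}methyl)phenol | COc1ccc([C@@H](O)c2nc(N)n(C)c2Cc2ccc(O)cc2)cc1
F6 | step 8 | 4-[(R)-(4-methoxyphenyl)(trimethylsilyloxy)methyl]-1-methyl-5-[4-(trimethylsilyloxy)benzyl]-1H-imidazol-2-amine | COc1ccc([C@@H](O[Si](C)(C)C)c2nc(N)n(C)c2Cc2ccc(O[Si](C)(C)C)cc2)cc1
F7 | step 8 | 4-({4-[(R)-(4-methoxyphenyl)(trimethylsilyloxy)methyl]-1-methyl-5-[4-(trimethylsilyloxy)benzyl]-1H-imidazol-2-yl}amino)-1-methyl-1H-imidazole-2,5-dione | COc1ccc([C@@H](O[Si](C)(C)C)c2nc(NC3=NC(=O)N(C)C3=O)n(C)c2Cc2ccc(O[Si](C)(C)C)cc2)cc1
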